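**Retrosynthetic overview**
- The α-methylene lactone is opened at its C–O bond to a trans-2-isopropenylcyclohexanol; the allylic methyl is oxidised and closed onto the neighbouring hydroxyl in one operation (key step). The side-chain ester C–O bond is cut just before, back to a ring diol and the (R)-Roche-derived acid.
- The cyclohexane comes from a carbonyl-ene closure of an acyclic aldehyde; the carbocycle is formed first, the lactone last.
- The aldehyde comes from the acid of an enantioselective boron-enolate Ireland–Claisen rearrangement of a (Z)-allylic ester, which makes the methyl/vinyl quaternary carbon and its neighbour.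
- The (Z)-allylic diol comes from reduction of a 6-alkenyl-4-methyl-5,6-dihydropyran-2-one (a temporary ring), itself from a catalytic asymmetric vinylogous aldol–lactonisation of 3-methylbut-2-enal.
- The silyloxymethyl-butenoic acid comes from 2-methylprop-2-en-1-ol and CO2.

Abbreviations: TBS = t-BuMe2Si, TES = Et3Si, Tol-BINAP = 2,2'-bis(di-p-tolylphosphino)-1,1'-binaphthyl.
Assumption: (S)-Tol-BINAP is taken to give the 6S lactone and the R,R boron controller the 2R,3R acid; if a first run shows the opposite sense, the mirror-image ligand or controller is used.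

Step 1
Reactants: 1 methyl 3-methylbut-2-enoate
Product: 2 [(1-methoxy-3-methylbuta-1,3-dien-1-yl)oxy]trimethylsilane
Conditions: LiN(i-Pr)2, THF, −78 °C; Me3SiCl, −78 °C → rt; distil
Reagents that add atoms: chlorotrimethylsilane, C[Si](C)(C)Cl
Why: Kinetic γ-deprotonation of the senecioate and O-silylation of the dienolate (silyl dienol ether formation) gives the vinylogous nucleophile; no stereocentre is formed.

Step 2
Reactants: 2 [(1-methoxy-3-methylbuta-1,3-dien-1-yl)oxy]trimethylsilane; 3 3-methylbut-2-enal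
Product: 4 (6S)-4-methyl-6-(2-methylprop-1-en-1-yl)-5,6-dihydro-2H-pyran-2-one
Conditions: Cu(O3SCF3)2 (10 mol %), (S)-Tol-BINAP (11 mol %), Bu4N[Ph3SiF2] (20 mol %), THF, −78 °C → rt; 1 M HCl
Reagents that add atoms: none
Why: The bisphosphine copper dienolate made by fluoride transmetalation adds through its γ-carbon to one face of the aldehyde and the Z-aldolate closes onto the ester (catalytic asymmetric vinylogous Mukaiyama aldol–lactonisation), which sets C6 as S and locks the ring alkene as Z.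

Step 3
Reactants: 4 (6S)-4-methyl-6-(2-methylprop-1-en-1-yl)-5,6-dihydro-2H-pyran-2-one
Product: 5 (2Z,5S)-3,7-dimethylocta-2,6-diene-1,5-diol
Conditions: i-Bu2AlH (3.5 equiv), CH2Cl2, −78 → 0 °C; aq. KNaC4H4O6
Reagents that add atoms: none
Why: 1,2-Hydride reduction of the conjugated lactone through the lactol (i-Bu2AlH reduction) opens the ring to the ene-diol, carrying over the Z alkene and the carbinol centre unchanged.

Step 4
Reactants: 6 2-methylprop-2-en-1-ol
Product: 9 3-[(TBSO)methyl]but-3-enoic acid, via dilithium salt 7 (not isolated), via bis-silyl ester 8 (not isolated)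
Conditions: n-BuLi (2.2 equiv), TMEDA, Et2O–hexane, 0 °C → rt; CO2, −78 °C; t-BuMe2SiCl (2.5 equiv), imidazole (cat.), DMF, rt; AcOH–THF–H2O, 0 °C
Reagents that add atoms: carbon dioxide, O=C=O; tert-butyldimethylsilyl chloride, CC(C)(C)[Si](C)(C)Cl
Why: Alkoxide-directed allylic lithiation gives a 2-substituted allyllithium with two equivalent CH2 ends that is carboxylated (carbonation of an organolithium), both oxygens are silylated and only the labile silyl ester is hydrolysed on work-up, so the hydroxy acid never has the chance to lactonise; no stereocentre.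

Step 5
Reactants: 5 (2Z,5S)-3,7-dimethylocta-2,6-diene-1,5-diol; 9 3-[(TBSO)methyl]but-3-enoic acid
Product: 10 (2Z,5S)-5-hydroxy-3,7-dimethylocta-2,6-dien-1-yl 3-[(TBSO)methyl]but-3-enoate
Conditions: DCC (1.05 equiv), DMAP (5 mol %), CH2Cl2, −20 °C
Reagents that add atoms: none
Why: Steglich esterification acylates the unhindered primary allylic hydroxyl well ahead of the secondary one under neutral conditions that avoid cyclodehydration of the diol; no stereocentre is touched.

Step 6
Reactants: 10 (2Z,5S)-5-hydroxy-3,7-dimethylocta-2,6-dien-1-yl 3-[(TBSO)methyl]but-3-enoate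
Product: 11 (2Z,5S)-3,7-dimethyl-5-(TESO)octa-2,6-dien-1-yl 3-[(TBSO)methyl]but-3-enoate
Conditions: Et3SiCl, imidazole, CH2Cl2, 0 °C
Reagents that add atoms: chlorotriethylsilane, CC[Si](CC)(CC)Cl
Why: Silyl ether formation masks the secondary alcohol with a group that can later be removed in the presence of the primary TBS ether; the stereocentre is not touched.

Step 7
Reactants: 11 (2Z,5S)-3,7-dimethyl-5-(TESO)octa-2,6-dien-1-yl 3-[(TBSO)methyl]but-3-enoate
Product: 13 (2R,3R,5S)-2-[3-(TBSO)prop-1-en-2-yl]-3-ethenyl-3,7-dimethyl-5-(TESO)oct-6-enoic acid, via boron ketene acetal 12 (not isolated)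
Conditions: (4R,5R)-2-bromo-1,3-bis{[3,5-bis(trifluoromethyl)phenyl]sulfonyl}-4,5-diphenyl-1,3,2-diazaborolidine (1.2 equiv), Et3N (1.4 equiv), PhMe–hexane, −78 °C then 4 °C, 48 h; aq. HCl
Reagents that add atoms: none
Why: Soft enolisation gives the boron ketene acetal with the alkenyl arm cis to the allyloxy oxygen and the chair [3,3] shift (enantioselective boron-enolate Ireland–Claisen rearrangement) makes C2 and C3 together; the Z alkene puts the chain CH2 axial and the methyl equatorial, which fixes their relative configuration, and the C2-symmetric sulfonamide controller shields one enolate face, which fixes the absolute configuration independently of C5.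

Step 8
Reactants: 13 (2R,3R,5S)-2-[3-(TBSO)prop-1-en-2-yl]-3-ethenyl-3,7-dimethyl-5-(TESO)oct-6-enoic acid
Product: 15 (2R,3R,5S)-2-[3-(TBSO)prop-1-en-2-yl]-3-ethenyl-3,7-dimethyl-5-(TESO)oct-6-enal, via trimethylsilyl ester 14 (not isolated)
Conditions: Me3SiCl, Et3N, CH2Cl2, 0 °C; i-Bu2AlH (1.1 equiv), −78 °C; aq. KNaC4H4O6
Reagents that add atoms: none
Why: The silyl ester takes one hydride at −78 °C and the aluminium hemiacetal survives until work-up (partial reduction of an acid through its trimethylsilyl ester), so the aldehyde forms without epimerising C2.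

Step 9
Reactants: 15 (2R,3R,5S)-2-[3-(TBSO)prop-1-en-2-yl]-3-ethenyl-3,7-dimethyl-5-(TESO)oct-6-enal
Product: 17 (1S,2R,3R,4R,5R)-4-[3-(TBSO)prop-1-en-2-yl]-5-ethenyl-5-methyl-2-(prop-1-en-2-yl)cyclohexane-1,3-diol, via silyl ether 16 (not isolated)
Conditions: Me2AlCl (1.5 equiv), CH2Cl2, −78 → −40 °C; aq. NaHCO3; PPTS (10 mol %), MeOH, 0 °C
Reagents that add atoms: none
Why: Lewis-acid carbonyl-ene cyclisation of the citronellal type runs through a chair with the silyloxymethyl-propenyl arm, the silyloxy group and the reacting alkene equatorial, giving the new carbinol and the new isopropenyl-bearing carbon trans to each other and to their neighbours; mild acid methanolysis then removes the secondary TES ether and leaves the primary TBS ether.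

Step 10
Reactants: 18 methyl (2R)-3-hydroxy-2-methylpropanoate
Product: 20 (2R)-2-methyl-3-(TBSO)propanoic acid, via silyl ether ester 19 (not isolated)
Conditions: t-BuMe2SiCl, imidazole, DMF, rt; LiOH·H2O, THF–MeOH–H2O, 0 °C → rt; 1 M HCl to pH 3
Reagents that add atoms: tert-butyldimethylsilyl chloride, CC(C)(C)[Si](C)(C)Cl; lithium hydroxide, [Li+].[OH-]
Why: Silylation followed by saponification of the crude ester at 0 °C gives the protected acid without epimerising the purchased R centre.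

Step 11
Reactants: 17 (1S,2R,3R,4R,5R)-4-[3-(TBSO)prop-1-en-2-yl]-5-ethenyl-5-methyl-2-(prop-1-en-2-yl)cyclohexane-1,3-diol; 20 (2R)-2-methyl-3-(TBSO)propanoic acid
Product: 21 (1S,2S,3R,4R,5R)-4-[3-(TBSO)prop-1-en-2-yl]-5-ethenyl-3-hydroxy-5-methyl-2-(prop-1-en-2-yl)cyclohexyl (2R)-2-methyl-3-(TBSO)propanoate
Conditions: DCC (1.2 equiv), DMAP (10 mol %), CH2Cl2, 0 °C
Reagents that add atoms: none
Why: Steglich esterification goes to the C1 hydroxyl, which has a CH2 on one side, in preference to the C3 hydroxyl, which sits between two propenyl-bearing carbons; no stereocentre changes (the C2 descriptor changes only by priority).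

Step 12
Reactants: 21 (1S,2S,3R,4R,5R)-4-[3-(TBSO)prop-1-en-2-yl]-5-ethenyl-3-hydroxy-5-methyl-2-(prop-1-en-2-yl)cyclohexyl (2R)-2-methyl-3-(TBSO)propanoate
Product: 24 (3aR,4S,6R,7R,7aR)-7-[3-(TBSO)prop-1-en-2-yl]-6-ethenyl-6-methyl-3-methylidene-2-oxooctahydro-1-benzofuran-4-yl (2R)-2-methyl-3-(TBSO)propanoate, via allylic alcohol 22 (not isolated), via lactol 23 (not isolated)
Conditions: SeO2 (0.2 equiv), t-BuOOH (2 equiv), CH2Cl2, 0 °C → rt; then 4-acetamido-TEMPO (10 mol %), PhI(OAc)2 (2.4 equiv), same flask, rt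
Reagents that add atoms: tert-butyl hydroperoxide, CC(C)(C)OO
Why: Proposed new method: a one-flask relay in which catalytic SeO2 (tetravalent selenium, turned over by t-BuOOH) hydroxylates the isopropenyl methyl group by the ene/[2,3]-shift path, the oxoammonium ion made from the nitroxyl and PhI(OAc)2 then oxidises only this new primary allylic alcohol, the neighbouring equatorial hydroxyl traps the aldehyde as the trans-fused lactol and a second oxoammonium turnover gives the lactone, so the ring-closing C–O bond and the carbonyl are made in one operation with no change at any stereocentre; the other arm is spared because its alkene is inductively deactivated by the silyloxymethyl group and the vinyl group has no allylic hydrogen; the closest known reactions are SeO2/t-BuOOH allylic hydroxylation and nitroxyl/PhI(OAc)2 oxidative lactonisation of 1,4-diols, which have not been combined on a 2-isopropenylcyclohexanol.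

Step 13
Reactants: 24 (3aR,4S,6R,7R,7aR)-7-[3-(TBSO)prop-1-en-2-yl]-6-ethenyl-6-methyl-3-methylidene-2-oxooctahydro-1-benzofuran-4-yl (2R)-2-methyl-3-(TBSO)propanoate
Product: 25 (3aR,4S,6R,7R,7aR)-6-ethenyl-7-(3-hydroxyprop-1-en-2-yl)-6-methyl-3-methylidene-2-oxooctahydro-1-benzofuran-4-yl (2R)-3-hydroxy-2-methylpropanoate
Conditions: HF·pyridine, pyridine–THF, 0 °C → rt
Reagents that add atoms: none
Why: Buffered fluoride desilylation frees both primary alcohols at once without touching the ester, the α-methylene lactone or any stereocentre.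

**Compound list**
1 | methyl 3-methylbut-2-enoate | COC(=O)C=C(C)C | starting material
2 | [(1-methoxy-3-methylbuta-1,3-dien-1-yl)oxy]trimethylsilane (E/Z mixture at the ketene acetal) | C=C(C)C=C(OC)O[Si](C)(C)C | intermediate
3 | 3-methylbut-2-enal | CC(C)=CC=O | starting material
4 | (6S)-4-methyl-6-(2-methylprop-1-en-1-yl)-5,6-dihydro-2H-pyran-2-one | CC(C)=C[C@@H]1CC(C)=CC(=O)O1 | intermediate
5 | (2Z,5S)-3,7-dimethylocta-2,6-diene-1,5-diol | OC/C=C(C)\C[C@H](O)C=C(C)C | intermediate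
6 | 2-methylprop-2-en-1-ol | C=C(C)CO | starting material
7 | dilithium 3-(oxidomethyl)but-3-enoate | [Li+].[Li+].[O-]CC(=C)CC(=O)[O-] | intermediate
8 | tert-butyldimethylsilyl 3-[(TBSO)methyl]but-3-enoate | CC(C)(C)[Si](C)(C)OCC(=C)CC(=O)O[Si](C)(C)C(C)(C)C | intermediate
9 | 3-[(TBSO)methyl]but-3-enoic acid | CC(C)(C)[Si](C)(C)OCC(=C)CC(=O)O | intermediate
10 | (2Z,5S)-5-hydroxy-3,7-dimethylocta-2,6-dien-1-yl 3-[(TBSO)methyl]but-3-enoate | CC(C)(C)[Si](C)(C)OCC(=C)CC(=O)OC/C=C(C)\C[C@H](O)C=C(C)C | intermediate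
11 | (2Z,5S)-3,7-dimethyl-5-(TESO)octa-2,6-dien-1-yl 3-[(TBSO)methyl]but-3-enoate | CC(C)(C)[Si](C)(C)OCC(=C)CC(=O)OC/C=C(C)\C[C@H](O[Si](CC)(CC)CC)C=C(C)C | intermediate
12 | boron ketene acetal of 11: enol oxygen bonded to the (4R,5R)-4,5-diphenyl-1,3-bis{[3,5-bis(trifluoromethyl)phenyl]sulfonyl}-1,3,2-diazaborolidin-2-yl boron, alkenyl arm cis to the allyloxy oxygen | CC(C)(C)[Si](C)(C)OCC(=C)/C=C(\OC/C=C(C)\C[C@H](O[Si](CC)(CC)CC)C=C(C)C)OB1N(S(=O)(=O)c2cc(cc(c2)C(F)(F)F)C(F)(F)F)[C@H](c2ccccc2)[C@@H](c2ccccc2)N1S(=O)(=O)c1cc(cc(c1)C(F)(F)F)C(F)(F)F | intermediate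
13 | (2R,3R,5S)-2-[3-(TBSO)prop-1-en-2-yl]-3-ethenyl-3,7-dimethyl-5-(TESO)oct-6-enoic acid | OC(=O)[C@@H](C(=C)CO[Si](C)(C)C(C)(C)C)[C@@](C)(C=C)C[C@H](O[Si](CC)(CC)CC)C=C(C)C | intermediate
14 | trimethylsilyl (2R,3R,5S)-2-[3-(TBSO)prop-1-en-2-yl]-3-ethenyl-3,7-dimethyl-5-(TESO)oct-6-enoate | C[Si](C)(C)OC(=O)[C@@H](C(=C)CO[Si](C)(C)C(C)(C)C)[C@@](C)(C=C)C[C@H](O[Si](CC)(CC)CC)C=C(C)C | intermediate
15 | (2R,3R,5S)-2-[3-(TBSO)prop-1-en-2-yl]-3-ethenyl-3,7-dimethyl-5-(TESO)oct-6-enal | O=C[C@@H](C(=C)CO[Si](C)(C)C(C)(C)C)[C@@](C)(C=C)C[C@H](O[Si](CC)(CC)CC)C=C(C)C | intermediate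
16 | (1R,2R,3R,5S,6S)-2-[3-(TBSO)prop-1-en-2-yl]-3-ethenyl-3-methyl-6-(prop-1-en-2-yl)-5-(TESO)cyclohexan-1-ol | C=C[C@@]1(C)C[C@H](O[Si](CC)(CC)CC)[C@@H](C(C)=C)[C@H](O)[C@H]1C(=C)CO[Si](C)(C)C(C)(C)C | intermediate
17 | (1S,2R,3R,4R,5R)-4-[3-(TBSO)prop-1-en-2-yl]-5-ethenyl-5-methyl-2-(prop-1-en-2-yl)cyclohexane-1,3-diol | C=C[C@@]1(C)C[C@H](O)[C@@H](C(C)=C)[C@H](O)[C@H]1C(=C)CO[Si](C)(C)C(C)(C)C | intermediate
18 | methyl (2R)-3-hydroxy-2-methylpropanoate | COC(=O)[C@H](C)CO | starting material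
19 | methyl (2R)-2-methyl-3-(TBSO)propanoate | COC(=O)[C@H](C)CO[Si](C)(C)C(C)(C)C | intermediate
20 | (2R)-2-methyl-3-(TBSO)propanoic acid | OC(=O)[C@H](C)CO[Si](C)(C)C(C)(C)C | intermediate
21 | (1S,2S,3R,4R,5R)-4-[3-(TBSO)prop-1-en-2-yl]-5-ethenyl-3-hydroxy-5-methyl-2-(prop-1-en-2-yl)cyclohexyl (2R)-2-methyl-3-(TBSO)propanoate | C=C[C@@]1(C)C[C@H](OC(=O)[C@H](C)CO[Si](C)(C)C(C)(C)C)[C@@H](C(C)=C)[C@H](O)[C@H]1C(=C)CO[Si](C)(C)C(C)(C)C | intermediate
22 | (1S,2S,3R,4R,5R)-4-[3-(TBSO)prop-1-en-2-yl]-5-ethenyl-3-hydroxy-2-(3-hydroxyprop-1-en-2-yl)-5-methylcyclohexyl (2R)-2-methyl-3-(TBSO)propanoate | C=C[C@@]1(C)C[C@H](OC(=O)[C@H](C)CO[Si](C)(C)C(C)(C)C)[C@@H](C(=C)CO)[C@H](O)[C@H]1C(=C)CO[Si](C)(C)C(C)(C)C | intermediate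
23 | (3aR,4S,6R,7R,7aR)-7-[3-(TBSO)prop-1-en-2-yl]-6-ethenyl-2-hydroxy-6-methyl-3-methylideneoctahydro-1-benzofuran-4-yl (2R)-2-methyl-3-(TBSO)propanoate (both C2 epimers) | C=C[C@@]1(C)C[C@H](OC(=O)[C@H](C)CO[Si](C)(C)C(C)(C)C)[C@H]2C(=C)C(O)O[C@@H]2[C@H]1C(=C)CO[Si](C)(C)C(C)(C)C | intermediate
24 | (3aR,4S,6R,7R,7aR)-7-[3-(TBSO)prop-1-en-2-yl]-6-ethenyl-6-methyl-3-methylidene-2-oxooctahydro-1-benzofuran-4-yl (2R)-2-methyl-3-(TBSO)propanoate | C=C[C@@]1(C)C[C@H](OC(=O)[C@H](C)CO[Si](C)(C)C(C)(C)C)[C@H]2C(=C)C(=O)O[C@@H]2[C@H]1C(=C)CO[Si](C)(C)C(C)(C)C | intermediate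
25 | (3aR,4S,6R,7R,7aR)-6-ethenyl-7-(3-hydroxyprop-1-en-2-yl)-6-methyl-3-methylidene-2-oxooctahydro-1-benzofuran-4-yl (2R)-3-hydroxy-2-methylpropanoate | C=C[C@@]1(C)C[C@H](OC(=O)[C@H](C)CO)[C@H]2C(=C)C(=O)O[C@@H]2[C@H]1C(=C)CO | target

**Step count and risks**
Total steps: 13 (a one-flask sequence counts as one step). Longest linear sequence: 11 steps (1, 2, 3, 5, 6, 7, 8, 9, 11, 12, 13).

The three steps most likely to fail are 7, 9 and 12.

Step 7 may give poor enolate geometry or face control with this β,γ-unsaturated ester, or the bromoborane may attack the silyl ethers. The fallback sets out from 11 and drops the chiral controller: LiN(i-Pr)2 then Me3SiCl/Et3N in THF at −78 °C gives the trimethylsilyl ketene acetal F1, which rearranges on warming to a mixture of acid 13 and its 2S,3S diastereomer F2. Because C5 is already fixed these are diastereomers, not enantiomers, and are separated by chromatography; the route resumes at 13 at the cost of about half the material.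

Step 9 may fail through ionisation of the allylic silyl ether or isomerisation of the α-branched aldehyde under the aluminium Lewis acid.

Step 12 is untested as a single operation: residual peroxide and selenium species may interfere with the nitroxyl stage, or the acyloxy neighbour may slow the ene step. The fallback uses known reactions only and sets out from silyl ether 16, isolated after the ene step instead of being methanolysed. SeO2/t-BuOOH in CH2Cl2 gives the allylic alcohol F3; MnO2 in CH2Cl2 oxidises it through the lactol to the silyloxy lactone F4; PPTS in MeOH frees the secondary alcohol to give the hydroxy lactone F5; Steglich esterification with acid 20 then rejoins the route at 24.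

**Further compounds**
F1 | step 7 | trimethylsilyl ketene acetal of ester 11 (alkenyl arm cis to the allyloxy oxygen) | CC(C)(C)[Si](C)(C)OCC(=C)/C=C(\OC/C=C(C)\C[C@H](O[Si](CC)(CC)CC)C=C(C)C)O[Si](C)(C)C
F2 | step 7 | (2S,3S,5S)-2-[3-(TBSO)prop-1-en-2-yl]-3-ethenyl-3,7-dimethyl-5-(TESO)oct-6-enoic acid | OC(=O)[C@H](C(=C)CO[Si](C)(C)C(C)(C)C)[C@](C)(C=C)C[C@H](O[Si](CC)(CC)CC)C=C(C)C
F3 | step 12 | (1R,2R,3R,5S,6S)-2-[3-(TBSO)prop-1-en-2-yl]-3-ethenyl-6-(3-hydroxyprop-1-en-2-yl)-3-methyl-5-(TESO)cyclohexan-1-ol | C=C[C@@]1(C)C[C@H](O[Si](CC)(CC)CC)[C@@H](C(=C)CO)[C@H](O)[C@H]1C(=C)CO[Si](C)(C)C(C)(C)C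
F4 | step 12 | (3aS,4S,6R,7R,7aR)-7-[3-(TBSO)prop-1-en-2-yl]-6-ethenyl-6-methyl-3-methylidene-4-(TESO)hexahydro-1-benzofuran-2(3H)-one | C=C[C@@]1(C)C[C@H](O[Si](CC)(CC)CC)[C@H]2C(=C)C(=O)O[C@@H]2[C@H]1C(=C)CO[Si](C)(C)C(C)(C)C
F5 | step 12 | (3aR,4S,6R,7R,7aR)-7-[3-(TBSO)prop-1-en-2-yl]-6-ethenyl-4-hydroxy-6-methyl-3-methylidenehexahydro-1-benzofuran-2(3H)-one | C=C[C@@]1(C)C[C@H](O)[C@H]2C(=C)C(=O)O[C@@H]2[C@H]1C(=C)CO[Si](C)(C)C(C)(C)C
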